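With the dioxane ring numbered O1, C2 (syringyl ring B), C3 (C9 hydroxymethyl), O4 and ring A numbered C4a (on O4), C5 (OMe), C7 (propenal), C8a (on O1), the route exploits C3. It carries only O4, C2 and carboxyl-derived C9, the substitution pattern of a diazoacetate carbon inserted between a phenol oxygen and a formyl carbon. Cutting O4–C3 and C2–C3 leads to ethyl diazoacetate, a ring A bromophenol ester and O-pivaloyl syringaldehyde. One co-catalysed operation joins the three, sets C2 and C3 as the threo pair and closes no ring. The bromide later serves for O1–C8a closure.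

Key step: step 2

Assumption: the sense of induction of the chiral acid cannot be derived from precedent for this trio. The acid enantiomer that gives (2R,3S)-6 is chosen by a pilot run.
Remark on descriptors: the target is trans-(2S,3S). In the open-chain ester the same spatial arrangement is (2R,3S) in propanoate numbering, because CO2Et outranks the carbinol carbon. The ether carbon becomes S on reduction without any bond to it changing.

Step 1
Reactants: 1 syringaldehyde
Product: 2 4-formyl-2,6-dimethoxyphenyl pivalate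
Conditions: PivCl, Et3N, 4-(dimethylamino)pyridine (cat.), CH2Cl2, 0 °C to rt
Reagents that add atoms: pivaloyl chloride, CC(C)(C)C(=O)Cl
Why: Nucleophile-catalysed O-acylation of a phenol is routine, and it turns the donating para oxygen into a withdrawing acyloxy group, which makes the aldehyde a better electrophile for step 2.

Step 2
Reactants: 2 4-formyl-2,6-dimethoxyphenyl pivalate; 3 methyl 3-bromo-4-hydroxy-5-methoxybenzoate; 4 ethyl diazoacetate
Product: 6 ethyl (2R,3S)-2-[2-bromo-6-methoxy-4-(methoxycarbonyl)phenoxy]-3-[3,5-dimethoxy-4-(pivaloyloxy)phenyl]-3-hydroxypropanoate, via oxonium ylide 5 (not isolated)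
Conditions: Rh2(OAc)4 (2 mol %), 3,3'-bis(2,4,6-triisopropylphenyl)-1,1'-binaphthyl-2,2'-diyl hydrogen phosphate (10 mol %, used as whichever enantiomer delivers (2R,3S)-6), 4 Å MS, CH2Cl2, 0 °C; 4 (1.0 equiv) added by syringe pump over 6 h to 3 (1.2 equiv) and 2 (1.5 equiv)
Reagents that add atoms: none
Why: Proposed new method: Rh2(OAc)4 converts 4 into an electrophilic carbene that is captured by the only O–H present, that of 3, to give oxonium ylide 5 (in equilibrium with its enol), and the phosphoric acid binds this nucleophile through P=O and the formyl oxygen of 2 through P–OH, so that aldol-type C2–C3 bond formation can compete with the 1,2-proton shift. The closest known reaction type is the Rh2(OAc)4/chiral phosphoric acid co-catalysed three-component coupling of aryldiazoacetates, alcohols and imines or aldehydes through trapped protic oxonium ylides, whereas a phenol, an unsubstituted diazoacetate and a benzaldehyde of this kind have not been combined in this way. No ring is closed. C3 (R at the ester stage) and C2 (S) arise in the same transition state: the syn (threo) relation should follow from the compact hydrogen-bonded assembly, which keeps the aryloxy group and ring B apart, and the absolute sense from the 3,3'-aryl pockets of the acid, which leave one face of the aldehyde open. The step needs trapping to beat O–H insertion, and capture of the carbene by the phenol rather than by the aldehyde oxygen or the product alcohol; the pivaloyloxy group raises the electrophilicity of 2, both 2 and 3 are kept in excess, and 4 is the limiting reagent held at low concentration. Molecular sieves exclude water, which would otherwise act as a rival O–H donor.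

Step 3
Reactants: 6 ethyl (2R,3S)-2-[2-bromo-6-methoxy-4-(methoxycarbonyl)phenoxy]-3-[3,5-dimethoxy-4-(pivaloyloxy)phenyl]-3-hydroxypropanoate
Product: 8 methyl 3-bromo-4-{[(1S,2S)-1,3-dihydroxy-1-(4-hydroxy-3,5-dimethoxyphenyl)propan-2-yl]oxy}-5-methoxybenzoate, via diol pivalate 7 (not isolated)
Conditions: NaBH4, THF/MeOH 4:1, 0 °C to rt; then NaOMe, MeOH, rt; aq. NH4Cl
Reagents that add atoms: none
Why: In this chemoselective borohydride reduction the α-aryloxy-β-hydroxy ester is activated inductively and by the neighbouring alkoxyborohydride while the donor-substituted methyl benzoate is inert, and the following Zemplén-type methanolysis removes the aryl pivalate but can only regenerate the ring A methyl ester, with no bond at either stereocentre touched.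

Step 4
Reactants: 8 methyl 3-bromo-4-{[(1S,2S)-1,3-dihydroxy-1-(4-hydroxy-3,5-dimethoxyphenyl)propan-2-yl]oxy}-5-methoxybenzoate
Product: 9 methyl 3-bromo-4-{[(1S,2S)-3-(tert-butyldimethylsilyloxy)-1-[4-(tert-butyldimethylsilyloxy)-3,5-dimethoxyphenyl]-1-hydroxypropan-2-yl]oxy}-5-methoxybenzoate
Conditions: TBSCl (2.2 equiv), imidazole, DMF, 0 °C to rt
Reagents that add atoms: tert-butyldimethylsilyl chloride, CC(C)(C)[Si](C)(C)Cl
Why: Imidazole-promoted silylation discriminates by steric demand, so the phenol and the primary C9–OH react while the flanked secondary C2–OH stays free; this blocks the rival six-membered closure through C9–O and gives a phenol mask that, unlike the pivalate, survives iBu2AlH and shields the oxidisable syringyl phenol from MnO2.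

Step 5
Reactants: 9 methyl 3-bromo-4-{[(1S,2S)-3-(tert-butyldimethylsilyloxy)-1-[4-(tert-butyldimethylsilyloxy)-3,5-dimethoxyphenyl]-1-hydroxypropan-2-yl]oxy}-5-methoxybenzoate
Product: 10 methyl (2S,3S)-2-[4-(tert-butyldimethylsilyloxy)-3,5-dimethoxyphenyl]-3-[(tert-butyldimethylsilyloxy)methyl]-5-methoxy-2,3-dihydro-1,4-benzodioxine-7-carboxylate (numbering of the overview)
Conditions: Pd(OAc)2 (5 mol %), 2-(di-tert-butylphosphino)-1,1'-binaphthyl (7 mol %), Cs2CO3, toluene, 80 °C
Reagents that add atoms: none
Why: In this intramolecular Buchwald–Hartwig etherification zerovalent palladium inserts into C8a–Br, the C2 alkoxide binds and C–O reductive elimination forms O1–C8a without touching the C2–O bond, so the threo diol maps onto the trans dioxane with retention, and the bulky electron-rich phosphine favours reductive elimination over β-hydride elimination.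

Step 6
Reactants: 10 methyl (2S,3S)-2-[4-(tert-butyldimethylsilyloxy)-3,5-dimethoxyphenyl]-3-[(tert-butyldimethylsilyloxy)methyl]-5-methoxy-2,3-dihydro-1,4-benzodioxine-7-carboxylate
Product: 11 [(2S,3S)-2-[4-(tert-butyldimethylsilyloxy)-3,5-dimethoxyphenyl]-3-[(tert-butyldimethylsilyloxy)methyl]-5-methoxy-2,3-dihydro-1,4-benzodioxin-7-yl]methanol
Conditions: iBu2AlH (2.5 equiv), CH2Cl2, −78 to 0 °C; aq. potassium sodium tartrate
Reagents that add atoms: none
Why: Hydride reduction of the only remaining ester gives the primary benzylic alcohol, and the silyl ethers, aryl ethers and dioxane ring are inert to iBu2AlH.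

Step 7
Reactants: 11 [(2S,3S)-2-[4-(tert-butyldimethylsilyloxy)-3,5-dimethoxyphenyl]-3-[(tert-butyldimethylsilyloxy)methyl]-5-methoxy-2,3-dihydro-1,4-benzodioxin-7-yl]methanol
Product: 12 (2S,3S)-2-[4-(tert-butyldimethylsilyloxy)-3,5-dimethoxyphenyl]-3-[(tert-butyldimethylsilyloxy)methyl]-5-methoxy-2,3-dihydro-1,4-benzodioxine-7-carbaldehyde
Conditions: activated MnO2 (excess), CH2Cl2, rt
Reagents that add atoms: none
Why: MnO2 oxidation of an electron-rich benzylic alcohol stops at the aldehyde, and with no free phenol in the molecule no phenoxyl or quinone methide pathway can reach C2.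

Step 8
Reactants: 12 (2S,3S)-2-[4-(tert-butyldimethylsilyloxy)-3,5-dimethoxyphenyl]-3-[(tert-butyldimethylsilyloxy)methyl]-5-methoxy-2,3-dihydro-1,4-benzodioxine-7-carbaldehyde
Product: 13 (E)-3-[(2S,3S)-2-[4-(tert-butyldimethylsilyloxy)-3,5-dimethoxyphenyl]-3-[(tert-butyldimethylsilyloxy)methyl]-5-methoxy-2,3-dihydro-1,4-benzodioxin-7-yl]prop-2-enal
Conditions: Ph3P=CHCHO (1.3 equiv), toluene, 90 °C
Reagents that add atoms: (triphenylphosphoranylidene)acetaldehyde, O=CC=P(c1ccccc1)(c1ccccc1)c1ccccc1
Why: The Wittig reaction of a stabilised formyl ylide with an aryl aldehyde gives the E-enal, and a small excess of ylide with timely interruption limits a second homologation.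

Step 9
Reactants: 13 (E)-3-[(2S,3S)-2-[4-(tert-butyldimethylsilyloxy)-3,5-dimethoxyphenyl]-3-[(tert-butyldimethylsilyloxy)methyl]-5-methoxy-2,3-dihydro-1,4-benzodioxin-7-yl]prop-2-enal
Product: 14 bilagrewin, (E)-3-[(2S,3S)-2-(4-hydroxy-3,5-dimethoxyphenyl)-3-(hydroxymethyl)-5-methoxy-2,3-dihydro-1,4-benzodioxin-7-yl]prop-2-enal
Conditions: Et3N·3HF, THF, rt
Reagents that add atoms: none
Why: Fluoride-mediated desilylation with a nearly neutral HF source cleaves both Si–O bonds in one operation, leaves the enal alone and avoids a free phenoxide that could open the dioxane at C2 through a quinone methide.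

Compound list
1 | syringaldehyde (4-hydroxy-3,5-dimethoxybenzaldehyde) | COc1cc(C=O)cc(OC)c1O | starting material
2 | 4-formyl-2,6-dimethoxyphenyl pivalate | COc1cc(C=O)cc(OC)c1OC(=O)C(C)(C)C | intermediate
3 | methyl 3-bromo-4-hydroxy-5-methoxybenzoate | COC(=O)c1cc(Br)c(O)c(OC)c1 | starting material
4 | ethyl diazoacetate | CCOC(=O)C=[N+]=[N-] | starting material
5 | protic oxonium ylide from 3 and the carbene of 4 (tautomer of the corresponding enol) | CCOC(=O)[CH-][OH+]c1c(Br)cc(C(=O)OC)cc1OC | intermediate
6 | ethyl (2R,3S)-2-[2-bromo-6-methoxy-4-(methoxycarbonyl)phenoxy]-3-[3,5-dimethoxy-4-(pivaloyloxy)phenyl]-3-hydroxypropanoate (threo) | COc1cc([C@H](O)[C@H](C(=O)OCC)Oc2c(Br)cc(C(=O)OC)cc2OC)cc(OC)c1OC(=O)C(C)(C)C | intermediate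
7 | methyl 3-bromo-4-{[(1S,2S)-1-[3,5-dimethoxy-4-(pivaloyloxy)phenyl]-1,3-dihydroxypropan-2-yl]oxy}-5-methoxybenzoate | COc1cc([C@H](O)[C@H](CO)Oc2c(Br)cc(C(=O)OC)cc2OC)cc(OC)c1OC(=O)C(C)(C)C | intermediate
8 | methyl 3-bromo-4-{[(1S,2S)-1,3-dihydroxy-1-(4-hydroxy-3,5-dimethoxyphenyl)propan-2-yl]oxy}-5-methoxybenzoate | COc1cc([C@H](O)[C@H](CO)Oc2c(Br)cc(C(=O)OC)cc2OC)cc(OC)c1O | intermediate
9 | methyl 3-bromo-4-{[(1S,2S)-3-(tert-butyldimethylsilyloxy)-1-[4-(tert-butyldimethylsilyloxy)-3,5-dimethoxyphenyl]-1-hydroxypropan-2-yl]oxy}-5-methoxybenzoate | COc1cc([C@H](O)[C@H](CO[Si](C)(C)C(C)(C)C)Oc2c(Br)cc(C(=O)OC)cc2OC)cc(OC)c1O[Si](C)(C)C(C)(C)C | intermediate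
10 | methyl (2S,3S)-2-[4-(tert-butyldimethylsilyloxy)-3,5-dimethoxyphenyl]-3-[(tert-butyldimethylsilyloxy)methyl]-5-methoxy-2,3-dihydro-1,4-benzodioxine-7-carboxylate (trans) | COc1cc([C@@H]2Oc3cc(C(=O)OC)cc(OC)c3O[C@H]2CO[Si](C)(C)C(C)(C)C)cc(OC)c1O[Si](C)(C)C(C)(C)C | intermediate
11 | ring A benzylic alcohol of 10, (2S,3S) | COc1cc([C@@H]2Oc3cc(CO)cc(OC)c3O[C@H]2CO[Si](C)(C)C(C)(C)C)cc(OC)c1O[Si](C)(C)C(C)(C)C | intermediate
12 | ring A 7-carbaldehyde, (2S,3S) | COc1cc([C@@H]2Oc3cc(C=O)cc(OC)c3O[C@H]2CO[Si](C)(C)C(C)(C)C)cc(OC)c1O[Si](C)(C)C(C)(C)C | intermediate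
13 | bis-TBS ether of bilagrewin, (E), (2S,3S) | COc1cc([C@@H]2Oc3cc(/C=C/C=O)cc(OC)c3O[C@H]2CO[Si](C)(C)C(C)(C)C)cc(OC)c1O[Si](C)(C)C(C)(C)C | intermediate
14 | bilagrewin | COc1cc([C@@H]2Oc3cc(/C=C/C=O)cc(OC)c3O[C@H]2CO)cc(OC)c1O | target

Total step count: 9. Longest linear sequence: 9 steps (1 to 14). Compounds 3 and 4 enter as bought in step 2.

Steps most likely to fail

Step 2.
- **What may go wrong:** The proton shift within the ylide or enol may outrun the aldol trapping. The acid may protonate the diazo ester before the rhodium catalyst consumes it. Facial or syn/anti selectivity in the hydrogen-bonded assembly may be poor.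
- **Fallback:** This is known chemistry, an Evans boron syn-aldol of an aryloxyacetyl imide, and it sets out from 3. O-Alkylation with (R)-4-benzyl-3-(chloroacetyl)oxazolidin-2-one (K2CO3, NaI, acetone) should give the aryloxyacetyl imide F1. Enolisation with Bu2BOTf and iPr2NEt in CH2Cl2 at −78 °C, followed by addition of 2 through a Zimmerman–Traxler chair, should give the (2R,3S)-syn aldol imide F2. Reductive removal of the auxiliary with NaBH4 in THF/H2O comes back to the route at 7, which is then methanolysed as in step 3.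

Step 5.
- **What may go wrong:** β-Hydride elimination from the palladium alkoxide may oxidise the carbinol and remove the bromine. Reductive elimination may be sluggish at the hindered secondary alkoxide. Base-induced migration of ring A from O4 to the C2 oxygen may occur.
- **Fallback:** It sets out from 9 and forms O1–C2 instead of O1–C8a. Miyaura borylation (bis(pinacolato)diboron, PdCl2(dppf), KOAc, dioxane, 80 °C) should give the pinacol boronate F3. Oxidation with NaBO3·4H2O in THF/H2O should give the ring A phenol F4. A catalytic amount of p-toluenesulfonic acid in CH2Cl2 at 0 °C should then ionise the electron-rich benzylic alcohol, and the phenol closes onto the cation. C3 then steers C2 into the diequatorial trans arrangement, and the sequence comes back to the route at 10.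

Step 8.
- **What may go wrong:** The electron-rich aldehyde may convert slowly, while the enal already formed reacts again with the ylide.
- **Fallback:** It sets out from 12 and adds the two carbons at the ester level. A Horner–Wadsworth–Emmons reaction with triethyl phosphonoacetate (LiCl, DBU, MeCN) should give the (E)-cinnamate F5. iBu2AlH in CH2Cl2 at −78 °C should give the (E)-cinnamyl alcohol F6. MnO2 in CH2Cl2 then comes back to the route at 13.

Further compounds
F1 | step 2 | (R)-4-benzyl-3-{[2-bromo-6-methoxy-4-(methoxycarbonyl)phenoxy]acetyl}oxazolidin-2-one | COC(=O)c1cc(Br)c(OCC(=O)N2[C@H](Cc3ccccc3)COC2=O)c(OC)c1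
F2 | step 2 | (R)-4-benzyl-3-{(2R,3S)-2-[2-bromo-6-methoxy-4-(methoxycarbonyl)phenoxy]-3-[3,5-dimethoxy-4-(pivaloyloxy)phenyl]-3-hydroxypropanoyl}oxazolidin-2-one | COc1cc([C@H](O)[C@H](C(=O)N2[C@H](Cc3ccccc3)COC2=O)Oc2c(Br)cc(C(=O)OC)cc2OC)cc(OC)c1OC(=O)C(C)(C)C
F3 | step 5 | pinacol boronate of 9 (Bpin in place of Br), (1S,2S) | COc1cc([C@H](O)[C@H](CO[Si](C)(C)C(C)(C)C)Oc2c(B3OC(C)(C)C(C)(C)O3)cc(C(=O)OC)cc2OC)cc(OC)c1O[Si](C)(C)C(C)(C)C
F4 | step 5 | ring A phenol of 9 (OH in place of Br), (1S,2S) | COc1cc([C@H](O)[C@H](CO[Si](C)(C)C(C)(C)C)Oc2c(O)cc(C(=O)OC)cc2OC)cc(OC)c1O[Si](C)(C)C(C)(C)C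
F5 | step 8 | ethyl (E)-3-[(2S,3S)-bis-TBS-protected benzodioxin-7-yl]prop-2-enoate | COc1cc([C@@H]2Oc3cc(/C=C/C(=O)OCC)cc(OC)c3O[C@H]2CO[Si](C)(C)C(C)(C)C)cc(OC)c1O[Si](C)(C)C(C)(C)C
F6 | step 8 | (E)-3-[(2S,3S)-bis-TBS-protected benzodioxin-7-yl]prop-2-en-1-ol | COc1cc([C@@H]2Oc3cc(/C=C/CO)cc(OC)c3O[C@H]2CO[Si](C)(C)C(C)(C)C)cc(OC)c1O[Si](C)(C)C(C)(C)C
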